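**Retrosynthetic overview**

1. The last operations are acid release of two MOM ethers and, before that, dehydrogenation of a chroman to put the alkene into ring D (the dimethylpyran); the C3–C1' bond between ring C and ring B comes from a Suzuki–Miyaura coupling of a 3-iodochromone with a 2,2-dimethylchroman-6-yl boronate.
2. The boronate goes back, by a sterically governed aromatic C–H borylation, to 8-(methoxymethoxy)-2,2-dimethylchroman, and this to 1-iodo-2-(methoxymethoxy)benzene plus 4-bromo-2-methylbutan-2-ol.
3. Key disconnection: a palladium/norbornene (Catellani-type) annulation that alkylates C5'–H next to the iodide and then closes ring D by joining the iodine-bearing C4' to the tertiary carbinol oxygen.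
4. Enabling feature: on ring B the atoms C3' (O), C4' (O) and C5' (C) are contiguous, so the C3' oxygen blocks one ortho position of a C4' iodide and leaves C5'–H as the only ortho C–H; the ring D oxygen sits on a gem-dimethyl carbon, giving an alkoxide without beta-hydrogens that is fit for C–O reductive elimination.
5. Ring order: ring A is bought; ring D is fused onto ring B (key step); ring C is closed onto ring A by iodocyclisation of an enaminone; the two bicycles are then united.

Key step: step 2

Remark: the two palladium intermediates of the key step are drawn without their phosphine ligand, and the norbornane-containing one is racemic (one enantiomer drawn); the three starting materials are taken as catalogue compounds.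

**Route**

Step 1
Reactants: 1 2-iodophenol
Product: 2 1-iodo-2-(methoxymethoxy)benzene
Conditions: MOMCl, iPr2NEt, CH2Cl2, 0 °C to rt
Reagents that add atoms: chloromethyl methyl ether (MOMCl), COCCl
Why: O-alkylation of the phenol by the reactive alpha-chloro ether (Williamson-type acetal formation) should install a base-stable MOM ether.

Step 2
Reactants: 2 1-iodo-2-(methoxymethoxy)benzene; 3 4-bromo-2-methylbutan-2-ol
Product: 6 8-(methoxymethoxy)-2,2-dimethylchromane, via aryl-norbornyl palladacycle 4 (not isolated), via aryl palladium alkoxide chelate 5 (not isolated)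
Conditions: Pd(OAc)2 (5 mol %), XPhos (10 mol %), norbornene (1 equiv), Cs2CO3 (3 equiv), 3 (2 equiv), 1,4-dioxane, 100 °C
Reagents that add atoms: none
Why: Proposed new method: zerovalent palladium should insert into the C–I bond of 2, and norbornene carbopalladation followed by carbonate-assisted palladation of the only free ortho C–H should give palladacycle 4, which adds the primary C–Br bond of 3 to reach tetravalent palladium and forms the aryl–CH2 bond by reductive elimination; with both ortho positions then substituted, norbornene is expelled by beta-carbon elimination and the caesium alkoxide of the pendant tertiary alcohol binds divalent palladium to give chelate 5. Ring D then closes as a six-membered ring by aryl C–O reductive elimination from the seven-membered aryl(alkoxo)palladium chelate 5, joining the former C–I carbon to the carbinol oxygen and returning zerovalent palladium. The closest known reaction types are the Catellani ortho-alkylation with primary alkyl bromides, the palladium/norbornene annulations of aryl iodides with epoxides (to 2,3-dihydrobenzofurans) and with 2-bromobenzyl tertiary alcohols (to 6H-dibenzopyrans), which end in the same ipso C–O closure, and the palladium-catalysed cyclisation of 4-(2-halophenyl)-2-methylbutan-2-ols to 2,2-dimethylchromans. No stereocenter is formed. The step needs mono-alkylation at a single ortho site, secured by the OMOM group that blocks the other ortho position and also drives norbornene extrusion, and it needs C–O termination in preference to protodepalladation or beta-hydride loss, secured by a tertiary alkoxide without beta-hydrogens, the gem-dimethyl effect and a bulky biaryl phosphine.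

Step 3
Reactants: 6 8-(methoxymethoxy)-2,2-dimethylchromane
Product: 7 2-[8-(methoxymethoxy)-2,2-dimethylchroman-6-yl]-4,4,5,5-tetramethyl-1,3,2-dioxaborolane
Conditions: [Ir(OMe)(cod)]2 (1.5 mol %), 4,4'-di-tert-butyl-2,2'-bipyridine (3 mol %), B2pin2 (1 equiv), THF, 80 °C
Reagents that add atoms: bis(pinacolato)diboron (B2pin2), CC1(C)OB(OC1(C)C)B1OC(C)(C)C(C)(C)O1
Why: iridium-catalysed aromatic C–H borylation is sterically controlled, and C6–H is the only aromatic C–H without an ortho substituent (position 5 of a 1,2,3-trisubstituted benzene), so the boron should enter at the future C1'.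

Step 4
Reactants: 8 1-(2,4-dihydroxy-6-methoxyphenyl)ethan-1-one
Product: 9 1-[2-hydroxy-6-methoxy-4-(methoxymethoxy)phenyl]ethan-1-one
Conditions: MOMCl (1.05 equiv), iPr2NEt, CH2Cl2, 0 °C
Reagents that add atoms: chloromethyl methyl ether (MOMCl), COCCl
Why: selective O-alkylation is expected because the 2-OH is held in a hydrogen bond to the ketone, so the more acidic, unchelated 4-OH reacts.

Step 5
Reactants: 9 1-[2-hydroxy-6-methoxy-4-(methoxymethoxy)phenyl]ethan-1-one
Product: 10 (E)-3-(dimethylamino)-1-[2-hydroxy-6-methoxy-4-(methoxymethoxy)phenyl]prop-2-en-1-one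
Conditions: DMF-DMA, toluene, 95 °C
Reagents that add atoms: N,N-dimethylformamide dimethyl acetal (DMF-DMA), COC(OC)N(C)C
Why: condensation of the methyl ketone with the amide acetal (enaminone formation) should give the thermodynamically preferred E push-pull alkene.

Step 6
Reactants: 10 (E)-3-(dimethylamino)-1-[2-hydroxy-6-methoxy-4-(methoxymethoxy)phenyl]prop-2-en-1-one
Product: 11 3-iodo-5-methoxy-7-(methoxymethoxy)-4H-chromen-4-one
Conditions: I2, pyridine, CHCl3, rt
Reagents that add atoms: iodine, II
Why: iodine-mediated cyclisation of 2-hydroxyaryl enaminones to 3-iodochromones (iodination at the enaminone alpha-carbon, ring closure by the phenol, loss of dimethylamine) should close ring C, with pyridine buffering the acid so that the MOM ether persists.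

Step 7
Reactants: 11 3-iodo-5-methoxy-7-(methoxymethoxy)-4H-chromen-4-one; 7 2-[8-(methoxymethoxy)-2,2-dimethylchroman-6-yl]-4,4,5,5-tetramethyl-1,3,2-dioxaborolane
Product: 12 5-methoxy-7-(methoxymethoxy)-3-[8-(methoxymethoxy)-2,2-dimethylchroman-6-yl]-4H-chromen-4-one
Conditions: PdCl2(dppf) (5 mol %), Na2CO3, DME/H2O (4:1), 80 °C
Reagents that add atoms: none
Why: Suzuki–Miyaura coupling of a 3-iodochromone with an unhindered aryl boronate is the standard isoflavone assembly, and the mild carbonate base should spare the pyranone ring.

Step 8
Reactants: 12 5-methoxy-7-(methoxymethoxy)-3-[8-(methoxymethoxy)-2,2-dimethylchroman-6-yl]-4H-chromen-4-one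
Product: 13 5-methoxy-7-(methoxymethoxy)-3-[8-(methoxymethoxy)-2,2-dimethyl-2H-chromen-6-yl]-4H-chromen-4-one
Conditions: DDQ (2 equiv), 1,4-dioxane, reflux
Reagents that add atoms: none
Why: DDQ dehydrogenation of a 2,2-dimethylchroman to the 2,2-dimethylchromene should proceed by hydride abstraction from the benzylic C–H (cation stabilised by the ortho ring D oxygen) and loss of the adjacent proton, with no free phenol present to be oxidised.

Step 9
Reactants: 13 5-methoxy-7-(methoxymethoxy)-3-[8-(methoxymethoxy)-2,2-dimethyl-2H-chromen-6-yl]-4H-chromen-4-one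
Product: 14 glycyrrhizaisoflavone B, 7-hydroxy-3-(8-hydroxy-2,2-dimethyl-2H-chromen-6-yl)-5-methoxy-4H-chromen-4-one
Conditions: 3 M HCl, MeOH/THF, 45 °C
Reagents that add atoms: none
Why: acid-catalysed acetal exchange with methanol should cleave both aryl MOM ethers under conditions mild enough to leave the C5 methyl ether and the chromene alkene untouched.

**Compound list**

1 | 2-iodophenol | Oc1ccccc1I | starting material
2 | 1-iodo-2-(methoxymethoxy)benzene | COCOc1ccccc1I | intermediate
3 | 4-bromo-2-methylbutan-2-ol | CC(C)(O)CCBr | starting material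
4 | aryl-norbornyl palladacycle (not isolated; racemic, exo-cis, phosphine not drawn) | COCOc1cccc2c1[C@@H]1[C@H]3CC[C@H](C3)[C@@H]1[Pd]2 | intermediate
5 | aryl palladium alkoxide chelate (not isolated; seven-membered oxapalladacycle, phosphine not drawn) | COCOc1cccc2c1[Pd]OC(C)(C)CC2 | intermediate
6 | 8-(methoxymethoxy)-2,2-dimethylchromane | COCOc1cccc2c1OC(C)(C)CC2 | intermediate
7 | 2-[8-(methoxymethoxy)-2,2-dimethylchroman-6-yl]-4,4,5,5-tetramethyl-1,3,2-dioxaborolane | COCOc1cc(B3OC(C)(C)C(C)(C)O3)cc2c1OC(C)(C)CC2 | intermediate
8 | 1-(2,4-dihydroxy-6-methoxyphenyl)ethan-1-one | CC(=O)c1c(O)cc(O)cc1OC | starting material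
9 | 1-[2-hydroxy-6-methoxy-4-(methoxymethoxy)phenyl]ethan-1-one | CC(=O)c1c(O)cc(OCOC)cc1OC | intermediate
10 | (E)-3-(dimethylamino)-1-[2-hydroxy-6-methoxy-4-(methoxymethoxy)phenyl]prop-2-en-1-one | CN(C)/C=C/C(=O)c1c(O)cc(OCOC)cc1OC | intermediate
11 | 3-iodo-5-methoxy-7-(methoxymethoxy)-4H-chromen-4-one | COCOc1cc(OC)c2c(c1)occ(I)c2=O | intermediate
12 | 5-methoxy-7-(methoxymethoxy)-3-[8-(methoxymethoxy)-2,2-dimethylchroman-6-yl]-4H-chromen-4-one | COCOc1cc(OC)c2c(c1)occ(-c1cc(OCOC)c3c(c1)CCC(C)(C)O3)c2=O | intermediate
13 | 5-methoxy-7-(methoxymethoxy)-3-[8-(methoxymethoxy)-2,2-dimethyl-2H-chromen-6-yl]-4H-chromen-4-one | COCOc1cc(OC)c2c(c1)occ(-c1cc(OCOC)c3c(c1)C=CC(C)(C)O3)c2=O | intermediate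
14 | glycyrrhizaisoflavone B | COc1cc(O)cc2occ(-c3cc(O)c4c(c3)C=CC(C)(C)O4)c(=O)c12 | target

**Step count and risks**

Total step count: 9. Longest linear sequence: 6 (steps 1, 2, 3, 7, 8, 9; the branch through steps 4, 5, 6 is equally long).

Steps most likely to fail:

Step 2 (proposed method). After the ortho-alkylation, the arylpalladium species may be protonated or may re-insert norbornene faster than it closes the C–O bond, and the bromo alcohol may be consumed by base-induced cyclisation or elimination. The fallback sets out from 2 and comes back at 6, building the ring by the classical aryl propargyl ether route. Palladium-catalysed hydroxylation of 2 (Pd2(dba)3, t-BuXPhos, KOH, dioxane/H2O, 100 °C) should give 2-(methoxymethoxy)phenol F1. O-alkylation with 3-chloro-3-methylbut-1-yne (DBU, catalytic CuCl2, MeCN, 0 °C) should give 1-(methoxymethoxy)-2-[(2-methylbut-3-yn-2-yl)oxy]benzene F2. Heating in N,N-diethylaniline at 190 °C (Claisen rearrangement, hydrogen shift and oxa-6π electrocyclisation onto the only free ortho position) should give 8-(methoxymethoxy)-2,2-dimethyl-2H-chromene F3. Hydrogenation (H2, Pd/C, EtOAc) then returns 6, so that the borylation can be run on the alkene-free chroman as planned.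

Step 8. Hydride abstraction from the benzylic position may be too slow, because the cation is stabilised only by the ring D oxygen, so that conversion stalls or the electron-rich rings are attacked instead. The fallback sets out from 7 and comes back at 13, installing the alkene by a radical pathway at the fragment stage. Wohl–Ziegler bromination of 7 (NBS, AIBN, PhCF3, 80 °C) at its only benzylic CH2 should give racemic 2-[4-bromo-8-(methoxymethoxy)-2,2-dimethylchroman-6-yl]-4,4,5,5-tetramethyl-1,3,2-dioxaborolane F4. Elimination with DBU in toluene at 80 °C should give 2-[8-(methoxymethoxy)-2,2-dimethyl-2H-chromen-6-yl]-4,4,5,5-tetramethyl-1,3,2-dioxaborolane F5. Suzuki–Miyaura coupling of F5 with 11 under the conditions of step 7 then gives 13 directly.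

Step 9. Acid may add methanol or water across the styrene-type alkene of the chromene, or start cationic oligomerisation, before both acetals are cleaved. The fallback sets out from 12 and comes back at 14, exchanging the protecting groups while ring D is still saturated. Treatment of 12 with HCl in MeOH should give 7-hydroxy-3-(8-hydroxy-2,2-dimethylchroman-6-yl)-5-methoxy-4H-chromen-4-one F6. Acetylation (Ac2O, pyridine) should give 3-(8-acetoxy-2,2-dimethylchroman-6-yl)-5-methoxy-4-oxo-4H-chromen-7-yl acetate F7. DDQ in refluxing dioxane should give 3-(8-acetoxy-2,2-dimethyl-2H-chromen-6-yl)-5-methoxy-4-oxo-4H-chromen-7-yl acetate F8. Methanolysis of the acetates (K2CO3, MeOH, 0 °C to rt) then gives 14 without any acid.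

**Further compounds**

F1 | step 2 | 2-(methoxymethoxy)phenol | COCOc1ccccc1O
F2 | step 2 | 1-(methoxymethoxy)-2-[(2-methylbut-3-yn-2-yl)oxy]benzene | COCOc1ccccc1OC(C)(C)C#C
F3 | step 2 | 8-(methoxymethoxy)-2,2-dimethyl-2H-chromene | COCOc1cccc2c1OC(C)(C)C=C2
F4 | step 8 | 2-[4-bromo-8-(methoxymethoxy)-2,2-dimethylchroman-6-yl]-4,4,5,5-tetramethyl-1,3,2-dioxaborolane (racemic) | COCOc1cc(B3OC(C)(C)C(C)(C)O3)cc2c1OC(C)(C)CC2Br
F5 | step 8 | 2-[8-(methoxymethoxy)-2,2-dimethyl-2H-chromen-6-yl]-4,4,5,5-tetramethyl-1,3,2-dioxaborolane | COCOc1cc(B3OC(C)(C)C(C)(C)O3)cc2c1OC(C)(C)C=C2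
F6 | step 9 | 7-hydroxy-3-(8-hydroxy-2,2-dimethylchroman-6-yl)-5-methoxy-4H-chromen-4-one | COc1cc(O)cc2occ(-c3cc(O)c4c(c3)CCC(C)(C)O4)c(=O)c12
F7 | step 9 | 3-(8-acetoxy-2,2-dimethylchroman-6-yl)-5-methoxy-4-oxo-4H-chromen-7-yl acetate | COc1cc(OC(C)=O)cc2occ(-c3cc(OC(C)=O)c4c(c3)CCC(C)(C)O4)c(=O)c12
F8 | step 9 | 3-(8-acetoxy-2,2-dimethyl-2H-chromen-6-yl)-5-methoxy-4-oxo-4H-chromen-7-yl acetate | COc1cc(OC(C)=O)cc2occ(-c3cc(OC(C)=O)c4c(c3)C=CC(C)(C)O4)c(=O)c12
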